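In these flasks, reagent and free catalyst together destroy target a little faster, at equal concentrations, than they make it from substrate.

    substrate + catalyst intermediate A → catalyst intermediate B (k1 = 286 M⁻¹ min⁻¹)
    reagent + free catalyst ⇌ catalyst intermediate A (K2 = 9.45 M⁻¹, k2 = 445 M⁻¹ min⁻¹)
    reagent + free catalyst + target → free catalyst + over-reaction product (k3 = 3080 M⁻² min⁻¹)
    catalyst intermediate B ⇌ free catalyst + target (K4 = 0.311 M, k4 = 7.16 min⁻¹)

| setting | east | south | south-west | north-west |
|---|---|---|---|---|
| substrate | 0.010 M | 0.010 M | 0.010 M | 0.010 M |
| reagent | 0.00600 M | 0.0120 M | 0.0200 M | 0.0400 M |
| free catalyst | 0.17 mM | 0.17 mM | 0.17 mM | 0.17 mM |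
| time | 25 min | 25 min | 25 min | 25 min |

- "hardly changes" means that all values lie within two and a half points (for a concentration: within two and a half percent of the largest)
- run time (east): 25 min

- share of target in all that became target or over-reaction product for east, south, south-west, north-west, in this order
- the shape of the row from first to last (hardly changes / rises all the way / rises, then falls / falls all the way / falls, then rises)

I reckoned the small thing, the share lost, and not the large one. Catalyst intermediate A fell back at 47.1 min⁻¹ and went on with substrate at 2.86 min⁻¹, which is far slower. So target formed as c(reagent) times c(free catalyst) times c(substrate) times a constant 2550 M⁻² min⁻¹: the substrate constant times the forward binding constant, over the sum of those two rates, the second taken at the substrate charge. Over-reaction has the same first two factors, with c(target) in place of c(substrate), so they cancel in the ratio. What remains is the selectivity factor κ, the over-reaction constant over that target constant, 1.21. If a fraction X of the substrate has gone and target is still small against substrate, the share lost is about κX/2.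

The first setting is the reagent charge. It raises X, but by my reckoning less than in proportion: I held catalyst as catalyst intermediate A, at 8.91 M⁻¹ times c(reagent) per free catalyst, and as catalyst intermediate B, at 0.399 of A. At the charges, that made free catalyst 93.0 % of the catalyst charged in east and 66.7 % in north-west. With reagent and substrate held at their charges, my shares were 96.5 %, 93.5 %, 90.4 % and 84.8 %, falling throughout. The second setting is the run time. Stopping north-west at 12.5 min shrinks X, and I expected 91.9 %.

The forecast gave 96.6 %, 93.6 %, 90.3 % and 84 %, a row that falls all the way, on this ground: “More reagent means more conversion, so the share falls.” Its north-west figure lies 0.80 percentage points below mine.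

The flasks gave 96.6 %, 93.7 %, 90.3 % and 84.1 %, a row that falls all the way. North-west at 12.5 min stood at 91.7 %.

On the substrate that east really lost, 5.60 %, κ gives 96.6 %, and on the 24.9 % lost in north-west it gives 85.0 %, above the 84.1 % of that flask. In east, catalyst intermediate B and free catalyst with target relaxed toward each other, by that step alone, with a half-life of 0.0966 min, short against the run of 25 min. In east, the rate at which catalyst intermediate A was made over the rate at which it was used up, each step taken net, was 0.999 at 25.0 min, and it stood then at 4.53 % of the catalyst charged.

The rate constants are assumed; the result is computed.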